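**Retrosynthetic overview**

Numbering used throughout: C1 lactone carbonyl, C2 its CH2, C3 ring-fusion CH (bears O–O), C4 ring-fusion C(CH3)–O, C5 ring CH2, C6 C(CH3)(side chain)–O–O, C7–C16 side chain (C13=C14, C15=C16, phenyl on C16).
Endgame: C13=C14 by Horner–Wadsworth–Emmons olefination of a C13 aldehyde; before that, one oxidation turns a lactol into the γ-lactone and CH2OH into CHO, and a temporary C7≡C8 triple bond is saturated with diimide.
Key disconnection: the C5–C6 and O–C3 bonds, a [3+3] union of a ketone-derived α-methoxy hydroperoxide (C6 with its O–O unit) with (E)-4-methylpenta-2,4-dienal (C1–C5).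
Enabling feature: in the 1,2-dioxane ring, C6 is a ketone-level carbon bearing the O–O unit (a peroxycarbenium ion once methoxide leaves), C5 is the CH2 terminus of a C4=C5 isopropenyl group, and the distal peroxide oxygen sits on C3, the β-carbon of the C1 carbonyl; the C4 cation left by ring closure is trapped by the C1 oxygen, which closes the five-membered ring.
Stereocontrol and ring order: C3 is set by amine catalysis, then the 1,2-dioxane (C6) and the oxolane (C4) close in that order in the same flask, both relayed from C3; the alkyne at C7≡C8 serves as the small axial group on C6.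

Key step: step 6

Remark: compounds named as starting materials, the amine catalyst and (E)-1-phenylbuta-1,3-diene are taken as commercially available, and the facial sense of the amine catalyst is assigned from the usual shielding model of its (E)-iminium ion.

**Route**

Step 1
Reactants: 1 hept-6-yn-1-ol
Product: 2 tert-butyl(hept-6-yn-1-yloxy)diphenylsilane
Conditions: t-BuPh2SiCl, imidazole, CH2Cl2, 0 °C to rt
Reagents that add atoms: tert-butyl(chloro)diphenylsilane, CC(C)(C)[Si](Cl)(c1ccccc1)c1ccccc1
Why: Silyl ether formation at the primary alcohol; the tert-butyldiphenylsilyl ether should survive the organolithium, acid and Lewis acid steps and keeps the future C13 at the alcohol level.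

Step 2
Reactants: 2 tert-butyl(hept-6-yn-1-yloxy)diphenylsilane; 3 N-methoxy-N-methylacetamide
Product: 5 9-[(tert-butyldiphenylsilyl)oxy]non-3-yn-2-one, via lithium acetylide 4 (not isolated)
Conditions: n-BuLi, THF, −78 °C; then 3, −78 to 0 °C; H2O work-up
Reagents that add atoms: none
Why: Weinreb ketone synthesis; the chelated tetrahedral adduct of the acetylide and the N-methoxy-N-methylamide persists until work-up, so the ynone should form without over-addition.

Step 3
Reactants: 5 9-[(tert-butyldiphenylsilyl)oxy]non-3-yn-2-one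
Product: 6 tert-butyl[(8,8-dimethoxynon-6-yn-1-yl)oxy]diphenylsilane
Conditions: HC(OMe)3, MeOH, p-TsOH (cat.), rt
Reagents that add atoms: trimethyl orthoformate, COC(OC)OC
Why: Acid-catalysed ketalisation with the orthoformate as water scavenger; methanol should not add to the conjugated alkyne under acid catalysis.

Step 4
Reactants: 6 tert-butyl[(8,8-dimethoxynon-6-yn-1-yl)oxy]diphenylsilane
Product: 7 tert-butyl[(8-hydroperoxy-8-methoxynon-6-yn-1-yl)oxy]diphenylsilane (racemic)
Conditions: H2O2 (anhydrous, in Et2O, 1.5 equiv), camphorsulfonic acid (cat.), Et2O, −20 to 0 °C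
Reagents that add atoms: hydrogen peroxide, OO
Why: Acid-catalysed perhydrolysis of a ketal (one methoxy group exchanged for OOH through the oxocarbenium ion), held at mono-exchange by low temperature and limited H2O2; the new stereocentre is racemic and is erased when this carbon is ionised in step 6.

Step 5
Reactants: 8 methacrolein; 9 (triphenylphosphoranylidene)acetaldehyde
Product: 10 (2E)-4-methylpenta-2,4-dienal
Conditions: toluene, 60 °C (8 in excess)
Reagents that add atoms: none
Why: Wittig reaction of a stabilised ylide, which should give the E-enal; excess methacrolein suppresses a second homologation.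

Step 6
Reactants: 7 tert-butyl[(8-hydroperoxy-8-methoxynon-6-yn-1-yl)oxy]diphenylsilane; 10 (2E)-4-methylpenta-2,4-dienal
Product: 12 (3R,4aR,7aR)-3-{7-[(tert-butyldiphenylsilyl)oxy]hept-1-yn-1-yl}-6-methoxy-3,4a-dimethylhexahydrofuro[3,2-c][1,2]dioxine as a mixture of acetal epimers, via peroxy aldehyde 11 (not isolated)
Conditions: (R)-2-{bis[3,5-bis(trifluoromethyl)phenyl][(trimethylsilyl)oxy]methyl}pyrrolidine (10 mol%), PhCO2H (10 mol%), CH2Cl2, −20 °C (10 in slight excess); then Me3SiOTf (40 mol%), −78 °C
Reagents that add atoms: none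
Why: Proposed new method: the amine and 10 form the (E)-iminium ion, the catalyst covers the Si face of C3, and the OOH group of 7 adds to the Re face (oxa-Michael, O–C3 bond) to give 3R-11, the closest known reaction type being the amine-catalysed enantioselective peroxidation of enals with tertiary hydroperoxides. Me3SiOTf then ionises the methoxy peroxyketal of 11 to a peroxycarbenium ion at C6, which is attacked by C5 of the isopropenyl group (C5–C6 bond), the closest known reaction type being the Lewis-acid cyclisation of unsaturated peroxyketals to 1,2-dioxanes. The 1,2-dioxane closes 6-endo-trig through a chair in which the C3 side arm and the C6 methyl group are equatorial and the slim alkynyl group is axial, which sets C6 relative to C3. The tertiary C4 cation is captured by the aldehyde oxygen in a five-membered closure that can only reach the face cis to C2, so C4 follows C3 and the rings are cis-fused, and the resulting oxocarbenium ion takes back the methoxide lost from C6, so this stage is an isomerisation that needs only catalytic Me3SiOTf and gives C1 as an acetal mixture that step 9 erases. The step needs 1,4- rather than 1,6-addition (secured by iminium activation, which is strongest at C3) and C–C closure at C6 in the 6-endo mode (secured by the 1,1-disubstituted alkene, which makes C5 the nucleophilic carbon and C4 the tertiary cation).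

Step 7
Reactants: 12 (3R,4aR,7aR)-3-{7-[(tert-butyldiphenylsilyl)oxy]hept-1-yn-1-yl}-6-methoxy-3,4a-dimethylhexahydrofuro[3,2-c][1,2]dioxine
Product: 13 (3S,4aR,7aR)-3-{7-[(tert-butyldiphenylsilyl)oxy]heptyl}-6-methoxy-3,4a-dimethylhexahydrofuro[3,2-c][1,2]dioxine
Conditions: KO2CN=NCO2K (large excess), AcOH, MeOH, 0 °C to rt
Reagents that add atoms: none
Why: Diimide reduction; concerted syn transfer of H2 should saturate the triple bond (through the cis-alkene) and leave the O–O bond, the acetal and the silyl ether alone, where catalytic hydrogenation would cleave the peroxide; no stereocentre is touched (the descriptor at C6 changes only because the substituent priorities change).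

Step 8
Reactants: 13 (3S,4aR,7aR)-3-{7-[(tert-butyldiphenylsilyl)oxy]heptyl}-6-methoxy-3,4a-dimethylhexahydrofuro[3,2-c][1,2]dioxine
Product: 14 (3S,4aR,7aR)-3-(7-hydroxyheptyl)-3,4a-dimethylhexahydrofuro[3,2-c][1,2]dioxin-6-ol (lactol epimers)
Conditions: 48% aq. HF, MeCN, 0 °C to rt
Reagents that add atoms: water, O
Why: Aqueous HF should cleave the Si–O bond and hydrolyse the methyl acetal to the lactol, conditions that dialkyl peroxides tolerate; the lactol epimers are of no consequence.

Step 9
Reactants: 14 (3S,4aR,7aR)-3-(7-hydroxyheptyl)-3,4a-dimethylhexahydrofuro[3,2-c][1,2]dioxin-6-ol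
Product: 15 7-[(3S,4aR,7aR)-3,4a-dimethyl-6-oxohexahydrofuro[3,2-c][1,2]dioxin-3-yl]heptanal
Conditions: Dess–Martin periodinane (2.5 equiv), CH2Cl2, rt
Reagents that add atoms: none
Why: Dess–Martin oxidation should convert the lactol into the γ-lactone and the primary alcohol into the aldehyde in one operation under neutral, non-reducing conditions that leave the peroxide and all stereocentres untouched.

Step 10
Reactants: 15 7-[(3S,4aR,7aR)-3,4a-dimethyl-6-oxohexahydrofuro[3,2-c][1,2]dioxin-3-yl]heptanal; 16 diethyl [(2E)-3-phenylprop-2-en-1-yl]phosphonate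
Product: 18 plakortolide Q, via lithiated phosphonate 17 (not isolated)
Conditions: 16, LiN(SiMe3)2 (1.0 equiv), THF, −78 °C; then 15, −78 to 0 °C
Reagents that add atoms: none
Why: Horner–Wadsworth–Emmons olefination with a preformed allylic phosphonate anion, which should give the new C13=C14 bond with E geometry while the cinnamyl double bond stays E; one equivalent of the weakly basic anion at low temperature spares the β-peroxy lactone.

**Compound list**

1 | hept-6-yn-1-ol | C#CCCCCCO | starting material
2 | tert-butyl(hept-6-yn-1-yloxy)diphenylsilane | C#CCCCCCO[Si](c1ccccc1)(c1ccccc1)C(C)(C)C | intermediate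
3 | N-methoxy-N-methylacetamide | CC(=O)N(C)OC | starting material
4 | {7-[(tert-butyldiphenylsilyl)oxy]hept-1-yn-1-yl}lithium (lithium acetylide of 2) | [Li+].[C-]#CCCCCCO[Si](c1ccccc1)(c1ccccc1)C(C)(C)C | intermediate
5 | 9-[(tert-butyldiphenylsilyl)oxy]non-3-yn-2-one | CC(=O)C#CCCCCCO[Si](c1ccccc1)(c1ccccc1)C(C)(C)C | intermediate
6 | tert-butyl[(8,8-dimethoxynon-6-yn-1-yl)oxy]diphenylsilane | CC(OC)(OC)C#CCCCCCO[Si](c1ccccc1)(c1ccccc1)C(C)(C)C | intermediate
7 | tert-butyl[(8-hydroperoxy-8-methoxynon-6-yn-1-yl)oxy]diphenylsilane (racemic) | CC(OC)(OO)C#CCCCCCO[Si](c1ccccc1)(c1ccccc1)C(C)(C)C | intermediate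
8 | methacrolein (2-methylprop-2-enal) | CC(=C)C=O | starting material
9 | (triphenylphosphoranylidene)acetaldehyde | O=CC=P(c1ccccc1)(c1ccccc1)c1ccccc1 | starting material
10 | (2E)-4-methylpenta-2,4-dienal | CC(=C)/C=C/C=O | intermediate
11 | (3R)-3-({9-[(tert-butyldiphenylsilyl)oxy]-2-methoxynon-3-yn-2-yl}peroxy)-4-methylpent-4-enal (both epimers at the peroxyketal carbon) | O=CC[C@H](C(C)=C)OOC(C)(OC)C#CCCCCCO[Si](c1ccccc1)(c1ccccc1)C(C)(C)C | intermediate
12 | (3R,4aR,7aR)-3-{7-[(tert-butyldiphenylsilyl)oxy]hept-1-yn-1-yl}-6-methoxy-3,4a-dimethylhexahydrofuro[3,2-c][1,2]dioxine (acetal epimers; ring position 6 is C1 of the target numbering) | C[C@]1(C#CCCCCCO[Si](c3ccccc3)(c3ccccc3)C(C)(C)C)C[C@@]2(C)OC(OC)C[C@H]2OO1 | intermediate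
13 | (3S,4aR,7aR)-3-{7-[(tert-butyldiphenylsilyl)oxy]heptyl}-6-methoxy-3,4a-dimethylhexahydrofuro[3,2-c][1,2]dioxine (acetal epimers) | C[C@]1(CCCCCCCO[Si](c3ccccc3)(c3ccccc3)C(C)(C)C)C[C@@]2(C)OC(OC)C[C@H]2OO1 | intermediate
14 | (3S,4aR,7aR)-3-(7-hydroxyheptyl)-3,4a-dimethylhexahydrofuro[3,2-c][1,2]dioxin-6-ol (lactol epimers) | C[C@]1(CCCCCCCO)C[C@@]2(C)OC(O)C[C@H]2OO1 | intermediate
15 | 7-[(3S,4aR,7aR)-3,4a-dimethyl-6-oxohexahydrofuro[3,2-c][1,2]dioxin-3-yl]heptanal | C[C@]1(CCCCCCC=O)C[C@@]2(C)OC(=O)C[C@H]2OO1 | intermediate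
16 | diethyl [(2E)-3-phenylprop-2-en-1-yl]phosphonate | CCOP(=O)(C/C=C/c1ccccc1)OCC | starting material
17 | lithium salt of the α-carbanion of 16 | [Li+].CCOP(=O)([CH-]/C=C/c1ccccc1)OCC | intermediate
18 | plakortolide Q, (3S,4aR,7aR)-3,4a-dimethyl-3-[(7E,9E)-10-phenyldeca-7,9-dien-1-yl]tetrahydrofuro[3,2-c][1,2]dioxin-6(3H)-one | C[C@]1(CCCCCC/C=C/C=C/c2ccccc2)C[C@@]2(C)OC(=O)C[C@H]2OO1 | target

**Step count and risks**

Total step count: 10. Longest linear sequence: 9 (steps 1–4 and 6–10).

Steps most likely to fail:

1. Step 6 (bears the label). The peroxide may be lost from 11 by β-elimination before the ring closes. In the Lewis-acid stage the activated aldehyde may close onto the isopropenyl group in a carbonyl-ene reaction, or may fail to capture the C4 cation. The fallback uses known reaction types, sets out from 7 and 10, and returns at 15. The two stages are separated and the cation trap is changed. The amine-catalysed peroxidation is run alone and 11 is isolated. Chlorite oxidation (NaClO2, NaH2PO4, 2-methylbut-2-ene, t-BuOH/H2O) should give (3R)-3-({9-[(tert-butyldiphenylsilyl)oxy]-2-methoxynon-3-yn-2-yl}peroxy)-4-methylpent-4-enoic acid F1. Me3SiOTf or SnCl4 in CH2Cl2 at −78 °C should then close the 1,2-dioxane by the known 6-endo cyclisation of an unsaturated peroxyketal, with the carboxylic acid trapping the C4 cation, to give the alkynyl peroxy-lactone (3R,4aR,7aR)-3-{7-[(tert-butyldiphenylsilyl)oxy]hept-1-yn-1-yl}-3,4a-dimethyltetrahydrofuro[3,2-c][1,2]dioxin-6(3H)-one F2. Diimide should give the saturated silyl ether (3S,4aR,7aR)-3-{7-[(tert-butyldiphenylsilyl)oxy]heptyl}-3,4a-dimethyltetrahydrofuro[3,2-c][1,2]dioxin-6(3H)-one F3. Aqueous HF in MeCN should give the alcohol (3S,4aR,7aR)-3-(7-hydroxyheptyl)-3,4a-dimethyltetrahydrofuro[3,2-c][1,2]dioxin-6(3H)-one F4, and Dess–Martin oxidation returns to 15.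

2. Step 4. The exchange may run on to the geminal bis-hydroperoxide, or the acid may send the ketal back to the ynone. The fallback sets out from 2 and returns at 7. Sonogashira coupling of 2 with 2-bromopropene (PdCl2(PPh3)2, CuI, Et3N) should give tert-butyl[(8-methylnon-8-en-6-yn-1-yl)oxy]diphenylsilane F5. Ozonolysis of its 1,1-disubstituted alkene in MeOH/CH2Cl2 at −78 °C, where the alkyne is left alone, lets methanol trap the carbonyl oxide at the substituted carbon and should give 7 directly.

3. Step 10. Deprotonation next to the lactone carbonyl may open the 1,2-dioxane by retro-oxa-Michael reaction in competition with olefination, or E selectivity at C13=C14 may be incomplete. The fallback sets out from 15 and returns at 18. Methylenation with preformed Ph3P=CH2 (THF, −78 °C) should give (3S,4aR,7aR)-3,4a-dimethyl-3-(oct-7-en-1-yl)tetrahydrofuro[3,2-c][1,2]dioxin-6(3H)-one F6. Base-free cross-metathesis of F6 with (E)-1-phenylbuta-1,3-diene (second-generation Grubbs catalyst, CH2Cl2, 40 °C) should give 18.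

Further compounds
F1 | step 6 | (3R)-3-({9-[(tert-butyldiphenylsilyl)oxy]-2-methoxynon-3-yn-2-yl}peroxy)-4-methylpent-4-enoic acid | OC(=O)C[C@H](C(C)=C)OOC(C)(OC)C#CCCCCCO[Si](c1ccccc1)(c1ccccc1)C(C)(C)C
F2 | step 6 | (3R,4aR,7aR)-3-{7-[(tert-butyldiphenylsilyl)oxy]hept-1-yn-1-yl}-3,4a-dimethyltetrahydrofuro[3,2-c][1,2]dioxin-6(3H)-one | C[C@]1(C#CCCCCCO[Si](c3ccccc3)(c3ccccc3)C(C)(C)C)C[C@@]2(C)OC(=O)C[C@H]2OO1
F3 | step 6 | (3S,4aR,7aR)-3-{7-[(tert-butyldiphenylsilyl)oxy]heptyl}-3,4a-dimethyltetrahydrofuro[3,2-c][1,2]dioxin-6(3H)-one | C[C@]1(CCCCCCCO[Si](c3ccccc3)(c3ccccc3)C(C)(C)C)C[C@@]2(C)OC(=O)C[C@H]2OO1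
F4 | step 6 | (3S,4aR,7aR)-3-(7-hydroxyheptyl)-3,4a-dimethyltetrahydrofuro[3,2-c][1,2]dioxin-6(3H)-one | C[C@]1(CCCCCCCO)C[C@@]2(C)OC(=O)C[C@H]2OO1
F5 | step 4 | tert-butyl[(8-methylnon-8-en-6-yn-1-yl)oxy]diphenylsilane | CC(=C)C#CCCCCCO[Si](c1ccccc1)(c1ccccc1)C(C)(C)C
F6 | step 10 | (3S,4aR,7aR)-3,4a-dimethyl-3-(oct-7-en-1-yl)tetrahydrofuro[3,2-c][1,2]dioxin-6(3H)-one | C[C@]1(CCCCCCC=C)C[C@@]2(C)OC(=O)C[C@H]2OO1
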